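**Retrosynthetic overview**
1. Numbering (guaiane type): ring A = C1–C5. Cyclobutane B = C1, C5, C6, C10. Ring C = C6–C10. Butenolide D = C6–O–C12–C11=C7. C13 sits on C11, C14 on C10, C15 on C4. β is the face that carries O4. End game: the C8 tiglate follows an allylic hydroxylation, both acetates are set in one step, and ring D comes from the α-ketol C6–OH/C7=O plus a malonate that supplies C11–C13.
2. The cis-syn-cis 5-4-5 core comes from hydroxyl-directed hydrogenation of a cyclobutene C1=C5, which puts H1 and H5 on the β face beside O6 and C14.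
3. Key disconnection is the bond C6–C10. Rings B and C arise together when the seven-membered ring (C1, C5–C10) of a hydroazulene 2-siloxy-2,4-dienone undergoes a photochemical 4π electrocyclic ring contraction (7 → 5 + 4).
4. Enabling feature: C6–C10 is the bond shared by rings B and C, and it joins two fully substituted carbons that are 1,4-related through C5–C1. Removing it leaves the s-cis diene C10=C1–C5=C6 locked in a seven-membered ring next to C7=O. O4 and O6 are cis and 1,3-related, so one silicon atom can tie them and fix the sense of closure.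
5. The hydroazulene comes from a rhodium-catalysed [5+2] cycloaddition of an acyclic yne–vinylcyclopropane, itself made by an asymmetric aldol and a chelate-controlled methyl addition. Ring order: A + seven-membered ring (step 6), B + C (step 10), D (step 13).

Key step: step 10

Assumption: with but-2-ynal, the methyl-ketone enolate made with (+)-Ipc2BCl is taken to give the S carbinol; every later stereocentre follows from it.

Step 1
Reactants: 1 but-2-yn-1-ol
Product: 2 but-2-ynal
Conditions: MnO2, CH2Cl2, rt; filtered and used as a dried solution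
Reagents that add atoms: none
Why: Manganese dioxide oxidation of a propargylic alcohol stops at the volatile ynal, and no stereocentre is involved.

Step 2
Reactants: 3 cyclopropanecarbaldehyde; 4 1-(triphenyl-λ5-phosphanylidene)propan-2-one
Product: 5 (E)-4-cyclopropylbut-3-en-2-one
Conditions: CH2Cl2, reflux
Reagents that add atoms: none
Why: Wittig olefination with a stabilised ylide should give the E-enone that carries the vinylcyclopropane unit (C5–C9) and the future C4 carbonyl.

Step 3
Reactants: 5 (E)-4-cyclopropylbut-3-en-2-one; 2 but-2-ynal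
Product: 6 (5S,1E)-1-cyclopropyl-5-hydroxyoct-1-en-6-yn-3-one
Conditions: (+)-Ipc2BCl, Et3N, Et2O, 0 °C; then 2, −78 to −20 °C; H2O2, MeOH, pH 7 buffer
Reagents that add atoms: none
Why: In this Paterson boron aldol of a methyl ketone, the isopinocampheyl groups on boron differentiate the faces of the ynal, so reagent control sets the carbinol C2 as S.

Step 4
Reactants: 6 (5S,1E)-1-cyclopropyl-5-hydroxyoct-1-en-6-yn-3-one
Product: 7 (3R,5S,1E)-1-cyclopropyl-3-methyloct-1-en-6-yne-3,5-diol
Conditions: MeMgBr (excess), CH2Cl2/Et2O, −78 °C; aq. work-up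
Reagents that add atoms: methylmagnesium bromide, C[Mg]Br
Why: In this chelation-controlled 1,2-Grignard addition, the magnesium alkoxide at C2 ties the C4 carbonyl into a six-membered chelate and methyl enters axially while the alkenyl chain stays equatorial, which should give the 1,3-syn diol (C4 = R).

Step 5
Reactants: 7 (3R,5S,1E)-1-cyclopropyl-3-methyloct-1-en-6-yne-3,5-diol
Product: 8 (3R,5S,1E)-1-cyclopropyl-3-methyl-5-(triethylsilyloxy)oct-1-en-6-yn-3-ol
Conditions: TESCl, imidazole, CH2Cl2, 0 °C
Reagents that add atoms: chlorotriethylsilane, CC[Si](Cl)(CC)CC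
Why: Silylation picks the secondary propargylic hydroxyl over the tertiary one, shields C2–OH from the oxidation in step 8, and touches no stereocentre.

Step 6
Reactants: 8 (3R,5S,1E)-1-cyclopropyl-3-methyl-5-(triethylsilyloxy)oct-1-en-6-yn-3-ol
Product: 9 hydroazulene diene (C1=C10 and C6=C7; 2β-OTES; 4β-OH; 5α-H)
Conditions: [Rh(CO)2Cl]2 (5 mol %), toluene, 90 °C
Reagents that add atoms: none
Why: The rhodium-catalysed intramolecular [5+2] cycloaddition of an alkyne with a vinylcyclopropane joins C1 to C5 and C10 to C9 with opening of the cyclopropane, so ring A and the seven-membered ring form together with C14 already on C10; the new C5 stereocentre (H5 expected cis to C15) is erased in step 8.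

Step 7
Reactants: 9 hydroazulene diene
Product: 10 hydroazulene 6α,7α-diol
Conditions: OsO4 (2 mol %), NMO, acetone/H2O, 0 °C to rt
Reagents that add atoms: N-methylmorpholine N-oxide, C[N+]1([O-])CCOCC1; water, O
Why: Catalytic syn-dihydroxylation selects the cis-disubstituted C6=C7 over the tetrasubstituted C1=C10, and the two new carbinol centres (attack expected on the α face beside H5) are erased in step 8.

Step 8
Reactants: 10 hydroazulene 6α,7α-diol
Product: 11 diosphenol (6-hydroxy-1(10),5-dien-7-one)
Conditions: IBX (2-iodoxybenzoic acid), DMSO, rt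
Reagents that add atoms: none
Why: IBX oxidation takes a 1,2-diol to the 1,2-dione without C–C cleavage, and the dione should enolise toward C5 because that enol is conjugated with C1=C10 and hydrogen-bonded to C7=O, while the tertiary C4–OH and the silyl ether stay untouched.

Step 9
Reactants: 11 diosphenol
Product: 12 O4,O6-diisopropylsilylene dienone
Conditions: iPr2Si(OTf)2, 2,6-lutidine, CH2Cl2, −20 to 0 °C
Reagents that add atoms: diisopropylsilyl bis(trifluoromethanesulfonate), CC(C)[Si](OS(=O)(=O)C(F)(F)F)(OS(=O)(=O)C(F)(F)F)C(C)C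
Why: Silylene protection of the 1,3-related tertiary alcohol and enol hydroxyl closes a six-membered dioxasiline, which freezes the enol as a dienol ether and ties O6 to the face on which O4 stands.

Step 10
Reactants: 12 O4,O6-diisopropylsilylene dienone
Product: 13 tricyclic 5-4-5 cyclobutene ketone (silylene retained)
Conditions: hν (365 nm LED), degassed MeCN (0.005 M), 0 °C, borosilicate vessel
Reagents that add atoms: none
Why: Excitation of the 2-siloxycyclohepta-2,4-dienone triggers a disrotatory 4π electrocyclisation of the s-cis diene C10=C1–C5=C6, which forms the C6–C10 σ-bond and shifts the remaining π-bond to C1=C5, so the seven-membered ring is contracted by two atoms (C1 and C5) to cyclopentanone ring C. The closest known reaction type is the photochemical valence isomerisation of cyclohepta-2,4-dienones (eucarvone) and of tropolone ethers to bicyclo[3.2.0]hept-6-en-2-ones. Ring B closes as a cyclobutene in the electrocyclic 4π mode, and ring C is what remains of the seven-membered ring once this transannular bond is in place. C6 and C10 must be cis-fused, because disrotation inside a seven-membered ring turns C7 and C9 to one face and O6 and C14 to the other. The sense of disrotation is fixed by the one-atom silicon bridge, since O6 can only rise to the face on which O4 already stands (an O–Si–O bridge spanning C4–C5–C6 from opposite faces is out of geometric reach), so C4 dictates both new quaternary centres. The step needs periselectivity, secured because the ring holds only this one diene, and it needs the β,γ-unsaturated ketone product to escape a secondary 1,3-acyl shift, secured by irradiating at 365 nm where only the conjugated dienone absorbs.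

Step 11
Reactants: 13 tricyclic 5-4-5 cyclobutene ketone
Product: 14 cyclobutene triol ketone (2β,4β,6β-OH)
Conditions: HF·pyridine, pyridine, THF, 0 °C to rt
Reagents that add atoms: none
Why: Buffered fluoride desilylation removes the silicon tether and the triethylsilyl ether together under weakly acidic conditions that should not trigger an acyloin shift, and no stereocentre changes.

Step 12
Reactants: 14 cyclobutene triol ketone
Product: 15 cis-syn-cis triol ketone (1β-H; 5β-H)
Conditions: H2, [Ir(cod)(PCy3)(py)]PF6 (10 mol %), CH2Cl2, rt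
Reagents that add atoms: none
Why: In this hydroxyl-directed hydrogenation, the cationic iridium catalyst is held by the three allylic β-hydroxyls (C2, C4, C6) and should deliver both hydrogens to the β face of the strained tetrasubstituted C1=C5, setting C1 and C5 and folding ring A to the side of ring C.

Step 13
Reactants: 15 cis-syn-cis triol ketone; 16 allyl hydrogen malonate
Product: 20 allyl ester butenolide diol, via phenylboronate 17 (not isolated), via malonate ester 18 (not isolated), via butenolide boronate 19 (not isolated)
Conditions: PhB(OH)2, 4 Å MS, CH2Cl2, rt; then 16, DCC, DMAP (cat.), 0 °C to rt; then Et3N, rt; pinacol work-up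
Reagents that add atoms: none
Why: Only the cis-1,3-diol at C2/C4 can form a cyclic boronate, so the ketene-type DCC acylation with the malonic half ester reaches the hindered C6–OH alone, and an intramolecular Knoevenagel condensation on C7=O (5-exo aldol, then loss of water) closes ring D cis-fused with C13 as an ester before pinacol frees the diol.

Step 14
Reactants: 20 allyl ester butenolide diol
Product: 21 butenolide 13-carboxylic acid
Conditions: Pd(PPh3)4 (5 mol %), morpholine, THF, rt
Reagents that add atoms: none
Why: Palladium-catalysed allyl transfer (Tsuji–Trost deallylation) frees the C13 acid under neutral conditions that leave the lactone and the free hydroxyls alone.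

Step 15
Reactants: 21 butenolide 13-carboxylic acid
Product: 22 butenolide 2β,4β,13-triol
Conditions: BH3·SMe2, THF, 0 °C; aq. work-up
Reagents that add atoms: none
Why: Borane reduces a free carboxylic acid much faster than a conjugated lactone, and the tetrasubstituted electron-poor C7=C11 should resist hydroboration, so C13 alone reaches the alcohol level.

Step 16
Reactants: 22 butenolide 2β,4β,13-triol
Product: 23 2,13-diacetate
Conditions: Ac2O, pyridine, DMAP (cat.), CH2Cl2, 0 °C
Reagents that add atoms: acetic anhydride, CC(=O)OC(C)=O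
Why: Acetylation takes the primary C13 and secondary C2 hydroxyls in one operation and leaves the tertiary C4–OH free, with retention at C2.

Step 17
Reactants: 23 2,13-diacetate
Product: 24 8β-alcohol
Conditions: SeO2, 1,4-dioxane, 80 °C
Reagents that add atoms: selenium dioxide, O=[Se]=O
Why: In the SeO2 allylic hydroxylation, selenium should attack the α-carbon C11 of the butenolide from the convex β face and take the β hydrogen of C8 (the only ring methylene allylic to C7=C11) in an ene step, and the suprafacial [2,3] shift then returns oxygen to C8 on the same face, setting C8 as S.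

Step 18
Reactants: 24 8β-alcohol; 25 tigloyl chloride
Product: 26 CNP0210373.1 (target)
Conditions: pyridine, DMAP, CH2Cl2, 0 °C to rt
Reagents that add atoms: none
Why: Acylation of the secondary allylic C8–OH proceeds with retention, passes over the tertiary C4–OH, and uses the thermodynamically stable E acyl group, so the alkene geometry should hold.

**Compound list**
1 | but-2-yn-1-ol | CC#CCO | starting material
2 | but-2-ynal | CC#CC=O | intermediate
3 | cyclopropanecarbaldehyde | O=CC1CC1 | starting material
4 | 1-(triphenyl-λ5-phosphanylidene)propan-2-one | CC(=O)C=P(c1ccccc1)(c1ccccc1)c1ccccc1 | starting material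
5 | (E)-4-cyclopropylbut-3-en-2-one | CC(=O)/C=C/C1CC1 | intermediate
6 | (5S,1E)-1-cyclopropyl-5-hydroxyoct-1-en-6-yn-3-one | CC#C[C@@H](O)CC(=O)/C=C/C1CC1 | intermediate
7 | (3R,5S,1E)-1-cyclopropyl-3-methyloct-1-en-6-yne-3,5-diol (syn diol) | CC#C[C@@H](O)C[C@@](C)(O)/C=C/C1CC1 | intermediate
8 | (3R,5S,1E)-1-cyclopropyl-3-methyl-5-(triethylsilyloxy)oct-1-en-6-yn-3-ol | CC#C[C@@H](O[Si](CC)(CC)CC)C[C@@](C)(O)/C=C/C1CC1 | intermediate
9 | hydroazulene diene: bicyclo[5.3.0]decane with C1=C10 and C6=C7, 2β-OTES, 4β-OH, 4α-CH3, 10-CH3, 5α-H | CC1=C2[C@@H](O[Si](CC)(CC)CC)C[C@@](C)(O)[C@H]2C=CCC1 | intermediate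
10 | 6α,7α-diol of 9 | CC1=C2[C@@H](O[Si](CC)(CC)CC)C[C@@](C)(O)[C@H]2[C@H](O)[C@H](O)CC1 | intermediate
11 | diosphenol: C1=C10, C5=C6(OH), C7=O, 2β-OTES, 4β-OH | CC1=C2[C@@H](O[Si](CC)(CC)CC)C[C@@](C)(O)C2=C(O)C(=O)CC1 | intermediate
12 | O4,O6-diisopropylsilylene derivative of 11 (2-siloxycyclohepta-2,4-dienone) | CC1=C2[C@@H](O[Si](CC)(CC)CC)C[C@@]3(C)O[Si](C(C)C)(C(C)C)OC(C(=O)CC1)=C23 | intermediate
13 | 5-4-5 cyclobutene ketone: C1=C5, C6–C10 bond, 6β-O and 4β-O bridged by Si(iPr)2, 10β-CH3, C7=O, 2β-OTES | O=C1CC[C@]2(C)C3=C4[C@]12O[Si](C(C)C)(C(C)C)O[C@]4(C)C[C@@H]3O[Si](CC)(CC)CC | intermediate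
14 | cyclobutene triol ketone (2β,4β,6β-OH) | O=C1CC[C@]2(C)C3=C([C@]12O)[C@](C)(O)C[C@@H]3O | intermediate
15 | cis-syn-cis triol ketone (1β-H, 5β-H) | O=C1CC[C@]2(C)[C@@H]3[C@@H](O)C[C@@](C)(O)[C@@H]3[C@]12O | intermediate
16 | allyl hydrogen malonate | C=CCOC(=O)CC(=O)O | starting material
17 | O2,O4-phenylboronate of 15 | O=C1CC[C@]2(C)[C@@H]3[C@@H]4C[C@@](C)(OB(c5ccccc5)O4)[C@@H]3[C@]12O | intermediate
18 | O6 allyl malonate of 17 | O=C1CC[C@]2(C)[C@@H]3[C@@H]4C[C@@](C)(OB(c5ccccc5)O4)[C@@H]3[C@]12OC(=O)CC(=O)OCC=C | intermediate
19 | butenolide allyl ester, O2,O4-phenylboronate | C1C[C@]2(C)[C@@H]3[C@@H]4C[C@@](C)(OB(c5ccccc5)O4)[C@@H]3[C@@]23OC(=O)C(C(=O)OCC=C)=C13 | intermediate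
20 | butenolide allyl ester, 2β,4β-diol | C1C[C@]2(C)[C@@H]3[C@@H](O)C[C@@](C)(O)[C@@H]3[C@@]23OC(=O)C(C(=O)OCC=C)=C13 | intermediate
21 | butenolide 13-carboxylic acid, 2β,4β-diol | C1C[C@]2(C)[C@@H]3[C@@H](O)C[C@@](C)(O)[C@@H]3[C@@]23OC(=O)C(C(=O)O)=C13 | intermediate
22 | butenolide 2β,4β,13-triol | C1C[C@]2(C)[C@@H]3[C@@H](O)C[C@@](C)(O)[C@@H]3[C@@]23OC(=O)C(CO)=C13 | intermediate
23 | 2,13-diacetate, 4β-OH | C1C[C@]2(C)[C@@H]3[C@@H](OC(C)=O)C[C@@](C)(O)[C@@H]3[C@@]23OC(=O)C(COC(C)=O)=C13 | intermediate
24 | 8β-hydroxy-2,13-diacetate | O[C@H]1C[C@]2(C)[C@@H]3[C@@H](OC(C)=O)C[C@@](C)(O)[C@@H]3[C@@]23OC(=O)C(COC(C)=O)=C13 | intermediate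
25 | tigloyl chloride, (E)-2-methylbut-2-enoyl chloride | C/C=C(\C)C(=O)Cl | starting material
26 | CNP0210373.1, (1R,2S,4R,5R,6R,8S,10R) in the numbering above | C/C=C(\C)C(=O)O[C@H]1C[C@]2(C)[C@@H]3[C@@H](OC(C)=O)C[C@@](C)(O)[C@@H]3[C@@]23OC(=O)C(COC(C)=O)=C13 | target

**Totals**
Total step count: 18. Longest linear sequence: 17 (steps 1 and 3–18).

**Steps most likely to fail**

Step 10. The primary photoproduct is a β,γ-unsaturated ketone and may be consumed by a secondary 1,3-acyl shift. The strained siloxy ring may also slow the closure until unspecific photodecomposition takes over.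
Fallback (lactone first, sets out from 11, returns at 21):
- The acidic enol hydroxyl of 11 is esterified with methyl hydrogen malonate (DCC), and the malonate closes on C7 (Et3N, Knoevenagel) to the γ-alkylidene butenolide trienolide methyl ester F1.
- Irradiation at 365 nm performs the same 4π ring contraction on a chromophore whose product, the cyclobutene butenolide F2, has no ketone left for an acyl shift. The sense of closure then rests on allylic strain between O6 and the C15 methyl group.
- HF·pyridine gives the cyclobutene diol F3.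
- Hydroxyl-directed hydrogenation with [Ir(cod)(PCy3)(py)]PF6 gives the saturated methyl ester F4.
- LiOH followed by acidification (relactonisation) gives acid 21.

Step 13. Acylation of the neopentyl-like tertiary C6–OH may be too slow. The free α-ketol on the four-membered ring may meanwhile undergo an acyloin shift of C5 from C6 to C7, which relieves ring strain.
Fallback (neutral ylide lactonisation, C13 by cross-coupling, sets out from 15, returns at 22):
- 2,2-Dimethoxypropane with PPTS gives the O2,O4-acetonide F5.
- (Triphenylphosphoranylidene)ketene in warm toluene adds to C6–OH and closes by intramolecular Wittig reaction on C7 to the α-unsubstituted butenolide F6.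
- Bromination and dehydrobromination (Br2, then Et3N) give the α-bromobutenolide F7.
- Stille coupling with Bu3SnCH2OH and Pd(PPh3)4 gives the hydroxymethyl butenolide acetonide F8.
- Aqueous acetic acid removes the acetonide to give triol 22.

Step 17. The ene step on an electron-poor alkene may be sluggish. Forcing conditions may bring over-oxidation at C8 or acid-induced loss of the tertiary C4–OH.
Fallback (oxidise, reduce, invert, sets out from 23, returns at 26):
- Radical-type allylic oxidation with CrO3 and 3,5-dimethylpyrazole gives the C8 enone F9.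
- Luche reduction (NaBH4, CeCl3·7H2O) from the convex β face gives the 8α-alcohol F10.
- A Mitsunobu reaction with tiglic acid (PPh3, DIAD) inverts C8 and gives 26 directly.

**Further compounds**
F1 | step 10 | trienolide methyl ester (C1=C10, C5=C6, C7=C11; 2β-OTES, 4β-OH) | CC1=C2[C@@H](O[Si](CC)(CC)CC)C[C@@](C)(O)C2=C2OC(=O)C(C(=O)OC)=C2CC1
F2 | step 10 | cyclobutene butenolide methyl ester, 2β-OTES | C1C[C@]2(C)C3=C([C@@]24OC(=O)C(C(=O)OC)=C14)[C@](C)(O)C[C@@H]3O[Si](CC)(CC)CC
F3 | step 10 | cyclobutene butenolide methyl ester, 2β,4β-diol | C1C[C@]2(C)C3=C([C@@]24OC(=O)C(C(=O)OC)=C14)[C@](C)(O)C[C@@H]3O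
F4 | step 10 | saturated butenolide methyl ester, 2β,4β-diol | C1C[C@]2(C)[C@@H]3[C@@H](O)C[C@@](C)(O)[C@@H]3[C@@]23OC(=O)C(C(=O)OC)=C13
F5 | step 13 | O2,O4-acetonide of 15 | O=C1CC[C@]2(C)[C@@H]3[C@@H]4C[C@@](C)(OC(C)(C)O4)[C@@H]3[C@]12O
F6 | step 13 | α-unsubstituted butenolide acetonide | C1C[C@]2(C)[C@@H]3[C@@H]4C[C@@](C)(OC(C)(C)O4)[C@@H]3[C@@]23OC(=O)C=C13
F7 | step 13 | α-bromobutenolide acetonide | C1C[C@]2(C)[C@@H]3[C@@H]4C[C@@](C)(OC(C)(C)O4)[C@@H]3[C@@]23OC(=O)C(Br)=C13
F8 | step 13 | hydroxymethyl butenolide acetonide | C1C[C@]2(C)[C@@H]3[C@@H]4C[C@@](C)(OC(C)(C)O4)[C@@H]3[C@@]23OC(=O)C(CO)=C13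
F9 | step 17 | C8 enone of 23 | O=C1C[C@]2(C)[C@@H]3[C@@H](OC(C)=O)C[C@@](C)(O)[C@@H]3[C@@]23OC(=O)C(COC(C)=O)=C13
F10 | step 17 | 8α-alcohol (C8 epimer of 24) | O[C@@H]1C[C@]2(C)[C@@H]3[C@@H](OC(C)=O)C[C@@](C)(O)[C@@H]3[C@@]23OC(=O)C(COC(C)=O)=C13
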